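## The problem

Target 14 is (3-methylidene-2,3-dihydro-1-benzoxepin-7-yl)methyl octadecanoate. A benzene ring is fused through C5a and C9a to a seven-membered oxepine (O1, C2, C3, C4, C5) that carries an exocyclic CH2 on C3 and a ring alkene C4=C5, and C7 bears a stearoyloxymethyl group. There is no stereocenter. The only stereochemical element is the cis geometry of C4=C5, which the ring enforces in 14 but which an open-chain precursor must already have, because a trans alkene cannot bridge C5a and O1. The difficulty is the medium ring with its unsaturation at one exact position and oxidation level: the exocyclic alkene, C4=C5 and the arene are conjugated, and acid, strong base or radicals could move the exocyclic double bond into the ring or add across the diene. C2 is both allylic and an aryl ether carbon, and the C7 side chain is a para-alkoxybenzyl ester that ionizes under acid and is cleaved by hydride or alkoxide. The stearate therefore has to go on last, and the late steps must be neutral or basic. The feature that opens the route is positional: C7 is para to C9a, so a C7 carbon at the nitrile oxidation level activates a C9a–F bond toward the C2 oxygen and is afterwards reduced to the CH2O group.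

## Retrosynthesis

**Ester C–O bond (14 ⇒ 12 + 13).** The acyl C–O bond is cut first, giving benzylic alcohol 12 and stearoyl chloride 13. The ester would not survive the hydride and alkoxide steps that precede it, so it cannot be carried earlier. The cut removes eighteen carbons and leaves a C12 bicyclic alcohol. The forward acylation must avoid free HCl, since the para-alkoxybenzyl position ionizes easily.

**C7 oxidation level (12 ⇐ 11 ⇐ 9).** The hydroxymethyl group is traced through aldehyde 11 to nitrile 9. An ester would activate the ring less and could transesterify with the alkoxide of the ring closure; an aldehyde would react with that alkoxide and with the reducing metal used earlier. The nitrile is the strongest activating carbon substituent that is inert to every preceding step. The price is two reductions where an ester would need one. The forward steps must stop the first hydride addition at the aldimine stage and leave the diene alone.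

**O1–C9a bond (9 ⇒ 7), the key cut.** Opening the aryl ether bond gives the acyclic (Z)-dienol 7, in which every carbon and every double bond of the ring is already present.
- Against cutting O1–C2: that would need a free phenol ortho to an alkyne during the coupling steps, which tends to close to a benzofuran, or else a protecting group.
- Against cutting C4=C5: that closure would have to distinguish the two terminal alkenes of a 2-substituted butadiene.
- Against cutting C3–C4: that leaves the ring at the wrong unsaturation (see Alternative 3).

The forward reaction asks only that the C2 alkoxide displace fluoride at C9a, activated by the para nitrile, and that the cis geometry of C4=C5 is intact when it does so.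

**C4=C5 geometry (7 ⇐ 6).** The cis alkene is derived from the alkyne of enynol 6 by semi-reduction. A Wittig reaction with a semi-stabilized allylic ylide would give E/Z mixtures, and a stereodefined cross-coupling would need a preformed (Z)-vinyl metal. The alkyne also turns C4–C5 into a two-carbon linchpin that can be installed by two sp–sp2 couplings. The forward reduction must deliver both hydrogens syn, stop at the diene, and spare the 1,1-disubstituted alkene, the nitrile and the C–F bond.

**C3–C4 and C5–C5a bonds (6 ⇒ 4 + 5; 4 ⇐ 3 ⇒ 1 + 2).** Enynol 6 is cut at the alkyne–vinyl bond into arylacetylene 4 and 2-bromoprop-2-en-1-ol 5. Alkyne 4 is cut at the aryl–alkyne bond, via silyl alkyne 3, into 3-bromo-4-fluorobenzonitrile 1 and trimethylsilylacetylene 2. The aryl coupling comes first because 4 is a non-volatile solid, whereas the reverse order passes through a small volatile enynol. The forward couplings must leave the activated fluoride untouched, which tertiary amine bases allow. All four starting materials (1, 2, 5, 13) are commercial.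

## Roads not taken

**Alternative 1: Photochemical ring expansion of a chromene.**
- Cut and key step: the O1–C2 bond is formed last, and the seven-membered ring arises by isomerizing a six-membered one. Methyl 2,2-dimethyl-2H-chromene-6-carboxylate A1 would be irradiated at about 300 to 350 nm in flow. Electrocyclic opening of the pyran gives ortho-quinone methide A2, a 1,7-hydrogen shift from a methyl group to oxygen gives (Z)-dienylphenol A3, and a second photon is meant to add the phenol O–H across the diene termini to give methyl 3-methyl-2,5-dihydro-1-benzoxepine-7-carboxylate A4.
- Merits: A1 is an isomer of A4 and should be available in one or two steps from a commercial phenol. The key step consumes no reagent. The ester reduces to the benzylic alcohol in one step, where the nitrile of the chosen plan needs two.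
- Weak points: the cascade has several exits, namely reclosure of A2 to A1 (the usual photochromic behaviour), E/Z isomerization of A3, and five-membered closure at C4. More seriously, A4 has the wrong unsaturation: one double bond at C3=C4 and an sp3 C5, where 14 needs C3=CH2 and C4=C5. Converting A4 is a net dehydrogenation with control over where both double bonds end up, which means functionalization at C5 and an elimination that must not give the fully endocyclic diene.
- Comparison: Alternative 1 reaches a benzoxepine in fewer steps (two or three against five). The chosen plan arrives with every double bond in its final place and uses only ground-state reactions of known type.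

**Alternative 2: One-carbon ring expansion by dibromocarbene.**
- Cut and key step: the cut removes C4 with its bonds C3–C4 and C4–C5. 3-Methyl-6-[(triisopropylsilyloxy)methyl]-2H-chromene A5 would take up dibromocarbene (CHBr3, KOtBu) at its ring alkene. AgBF4 with 2,6-lutidine in the same flask would ionize one C–Br bond and open the ring-fusion bond to a seven-membered 2-bromoallyl cation spanning C3 to C5. Loss of a methyl proton would give 4-bromo-3-methylidene-7-[(triisopropylsilyloxy)methyl]-2,3-dihydro-1-benzoxepine A6.
- Merits: one flask forms two C–C bonds, enlarges the ring and creates both alkenes of the diene, with the cis C4=C5 geometry automatic. In this respect it is more direct than the chosen plan, which needs a separate Z-selective reduction before it can close the ring. The C7 carbon is at its final oxidation level throughout.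
- Weak points: A6 carries a bromine on C4 that 14 lacks, so a dienyl C–Br bond must be reduced without touching or isomerizing the diene. The cation can lose a C2 proton (giving an endocyclic enol ether) or be captured at C5, where the para oxygen O1 concentrates the charge. The silver Lewis acid meets an electron-rich benzylic silyl ether. A5 itself takes several steps and needs a silyl group put on and taken off.
- Comparison: step counts are similar (about eight or nine). The chosen plan has a closing step with a single possible site of attack, no extraneous atom to remove and no protecting group.

**Alternative 3: Nickel-catalysed reductive alkyne–aldehyde cyclization.**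
- Cut and key step: the cut is C3–C4. Methyl 3-(2-oxoethyl)-4-(prop-2-yn-1-yloxy)benzoate A7, with Ni(cod)2, 1,3-dimesitylimidazol-2-ylidene and Et3SiH, would couple alkyne and aldehyde through an oxanickelacycle. Hydrogen goes to the terminal alkyne carbon and silicon to oxygen, giving racemic methyl 3-methylidene-4-(triethylsilyloxy)-2,3,4,5-tetrahydro-1-benzoxepine-7-carboxylate A8.
- Merits: a ring C–C bond and the exocyclic methylene form in one catalytic step with unambiguous position. Reductive ynal cyclization is a known reaction class. The ester is a better handle than the nitrile (one reduction instead of two).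
- Weak points: the class is best established for five- and six-membered rings and internal alkynes. Here a seven-membered ring must form from a terminal alkyne, which zerovalent nickel readily oligomerizes. A7 is an enolizable arylacetaldehyde that needs about four steps (allylation, Claisen rearrangement, propargylation, oxidative cleavage beside an alkyne). A8 is not at the target's unsaturation: the C4 oxygen must be eliminated specifically toward C5, through an intermediate that can equally transpose or lose a C2 proton. A stereocenter is made only to be destroyed.
- Comparison: about ten steps in all. In C–C bond construction it is the more strategic route. The chosen plan is shorter, has the diene in place before ring closure, and needs no late elimination.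

Key step: step 5

Remark on the chemistry: compound 8 is listed as a discrete Meisenheimer anion; if the substitution is concerted, 8 describes the transition-state region and nothing in the route changes.

## Route

Step 1
Reactants: 1 3-bromo-4-fluorobenzonitrile; 2 trimethylsilylacetylene
Product: 3 4-fluoro-3-[(trimethylsilyl)ethynyl]benzonitrile
Conditions: PdCl2(PPh3)2 (2 mol %), CuI (4 mol %), Et3N, THF, 40 °C, sealed
Reagents that add atoms: trimethylsilylacetylene (compound 2), C[Si](C)(C)C#C
Why: Sonogashira coupling; the C–Br bond is activated toward oxidative addition by the ortho fluorine and the nitrile, and a tertiary amine base cannot displace the activated fluoride.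

Step 2
Reactants: 3 4-fluoro-3-[(trimethylsilyl)ethynyl]benzonitrile
Product: 4 3-ethynyl-4-fluorobenzonitrile
Conditions: K2CO3 (0.2 equiv), MeOH, 0 °C, short reaction time
Reagents that add atoms: none
Why: Base-catalysed protodesilylation of an alkynylsilane by methoxide attack at silicon; with catalytic carbonate in cold methanol, SNAr at the C–F bond should be far too slow to compete with the fast Si–C cleavage.

Step 3
Reactants: 4 3-ethynyl-4-fluorobenzonitrile; 5 2-bromoprop-2-en-1-ol
Product: 6 4-fluoro-3-[3-(hydroxymethyl)but-3-en-1-yn-1-yl]benzonitrile
Conditions: Pd(PPh3)4 (3 mol %), CuI (5 mol %), Et3N, THF, degassed, rt to 40 °C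
Reagents that add atoms: 2-bromoprop-2-en-1-ol (compound 5), OCC(Br)=C
Why: Sonogashira coupling of a terminal arylalkyne with a vinyl bromide, which tolerates the free allylic alcohol; exclusion of oxygen and a small excess of 5 should hold back oxidative dimerization of the alkyne.

Step 4
Reactants: 6 4-fluoro-3-[3-(hydroxymethyl)but-3-en-1-yn-1-yl]benzonitrile
Product: 7 4-fluoro-3-[(1Z)-3-(hydroxymethyl)buta-1,3-dien-1-yl]benzonitrile
Conditions: Zn dust activated with Cu(OAc)2 and AgNO3, MeOH/H2O 1:1, 25–40 °C, dark
Reagents that add atoms: none
Why: Boland semi-reduction; electron transfer from the activated zinc surface to the conjugated alkyne and protonation by the solvent deliver both hydrogens to the same face, which sets the cis geometry of the new alkene. The reagent should not reduce alkenes, nitriles or aryl fluorides, so it should stop at the diene.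

Step 5
Reactants: 7 4-fluoro-3-[(1Z)-3-(hydroxymethyl)buta-1,3-dien-1-yl]benzonitrile
Product: 9 3-methylidene-2,3-dihydro-1-benzoxepine-7-carbonitrile, via Meisenheimer anion 8 (not isolated)
Conditions: Cs2CO3 (2 equiv), DMSO (0.02 M), 60 °C, argon, dark
Reagents that add atoms: none
Why: Cs2CO3 in DMSO generates the primary allylic alkoxide of 7 in low stationary concentration; it adds to C9a, the fluorine-bearing carbon, to give Meisenheimer anion 8 with the charge spread over C5a, C7 and C9 and drawn onto the para nitrile, and loss of fluoride restores the arene and leaves the O1–C9a bond of 9. The closest known reaction type is intramolecular SNAr etherification of para-cyano or para-nitro aryl fluorides by tethered alkoxides, which is used for benzo-fused oxygen heterocycles including seven-membered ones. The oxepine closes in a formally 7-exo-trig mode, with the departing fluoride and the C9a–C9 π bond that relays charge to the nitrile outside the new ring. Closure is favoured because the cis C4=C5 alkene and the arene hold the C2 oxygen near C9a and leave only the C2–C3, C3–C4 and C5–C5a torsions to be fixed. No stereocenter is formed in 9 (the sp3 C9a of 8 is transient), and the cis C4=C5 geometry is carried in from step 4. Attack at C9a should win over addition to the nitrile because imidate formation is reversible and fluoride loss is not, and regioselectivity is trivial because only one carbon bears a leaving group. Dilution disfavours intermolecular etherification, and carbonate, unlike tert-butoxide or a hydride base, neither competes as a nucleophile for C9a nor is strong enough to deprotonate C2 and move the exocyclic alkene into the ring.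

Step 6
Reactants: 9 3-methylidene-2,3-dihydro-1-benzoxepine-7-carbonitrile
Product: 11 3-methylidene-2,3-dihydro-1-benzoxepine-7-carbaldehyde, via N-alumino aldimine 10 (not isolated)
Conditions: i-Bu2AlH (1.2 equiv), CH2Cl2, −78 °C; then aq. potassium sodium tartrate, 1 M HCl, 0 °C
Reagents that add atoms: water, O (aldehyde oxygen of 11); i-Bu2AlH, CC(C)C[AlH]CC(C)C (its aluminium stays only in intermediate 10)
Why: Partial reduction of an aryl nitrile with DIBAL-H; one hydride adds to give the N-alumino aldimine 10, which resists a second addition at low temperature and is hydrolysed to the aldehyde on cold, briefly acidic work-up. Hydroalumination of the diene does not occur at −78 °C.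

Step 7
Reactants: 11 3-methylidene-2,3-dihydro-1-benzoxepine-7-carbaldehyde
Product: 12 (3-methylidene-2,3-dihydro-1-benzoxepin-7-yl)methanol
Conditions: NaBH4, MeOH/THF, 0 °C
Reagents that add atoms: none
Why: Borohydride 1,2-reduction of an aryl aldehyde; the medium is neutral to basic, which suits the acid-labile para-alkoxybenzyl alcohol, and the diene is not reduced.

Step 8
Reactants: 12 (3-methylidene-2,3-dihydro-1-benzoxepin-7-yl)methanol; 13 stearoyl chloride
Product: 14 (3-methylidene-2,3-dihydro-1-benzoxepin-7-yl)methyl octadecanoate
Conditions: Et3N (1.5 equiv), DMAP (5 mol %), CH2Cl2, 0 °C to rt
Reagents that add atoms: stearoyl chloride (compound 13), CCCCCCCCCCCCCCCCCC(=O)Cl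
Why: DMAP-catalysed acylation of a primary alcohol through the acylpyridinium ion; excess amine removes HCl, so the electron-rich benzylic position should be neither ionized nor chlorinated.

## Compound list

1 | 3-bromo-4-fluorobenzonitrile | N#Cc1ccc(F)c(Br)c1 | starting material
2 | trimethylsilylacetylene | C[Si](C)(C)C#C | starting material
3 | 4-fluoro-3-[(trimethylsilyl)ethynyl]benzonitrile | N#Cc1ccc(F)c(C#C[Si](C)(C)C)c1 | intermediate
4 | 3-ethynyl-4-fluorobenzonitrile | N#Cc1ccc(F)c(C#C)c1 | intermediate
5 | 2-bromoprop-2-en-1-ol | OCC(Br)=C | starting material
6 | 4-fluoro-3-[3-(hydroxymethyl)but-3-en-1-yn-1-yl]benzonitrile | N#Cc1ccc(F)c(C#CC(=C)CO)c1 | intermediate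
7 | 4-fluoro-3-[(1Z)-3-(hydroxymethyl)buta-1,3-dien-1-yl]benzonitrile | N#Cc1ccc(F)c(/C=C\C(=C)CO)c1 | intermediate
8 | Meisenheimer anion: 7-cyano-9a-fluoro-3-methylidene-2,3-dihydro-9aH-1-benzoxepin-7-ide (charge shared by C5a, C7, C9 and the nitrile; C9a transiently sp3, racemic) | N#C[C-]1C=CC2(F)OCC(=C)C=CC2=C1 | intermediate (not isolated)
9 | 3-methylidene-2,3-dihydro-1-benzoxepine-7-carbonitrile | N#Cc1ccc2OCC(=C)C=Cc2c1 | intermediate
10 | N-(diisobutylalumanyl)-1-(3-methylidene-2,3-dihydro-1-benzoxepin-7-yl)methanimine | CC(C)C[Al](CC(C)C)N=Cc1ccc2OCC(=C)C=Cc2c1 | intermediate (not isolated)
11 | 3-methylidene-2,3-dihydro-1-benzoxepine-7-carbaldehyde | O=Cc1ccc2OCC(=C)C=Cc2c1 | intermediate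
12 | (3-methylidene-2,3-dihydro-1-benzoxepin-7-yl)methanol | OCc1ccc2OCC(=C)C=Cc2c1 | intermediate
13 | stearoyl chloride (octadecanoyl chloride) | CCCCCCCCCCCCCCCCCC(=O)Cl | starting material
14 | (3-methylidene-2,3-dihydro-1-benzoxepin-7-yl)methyl octadecanoate | C=C1C=Cc2cc(COC(=O)CCCCCCCCCCCCCCCCC)ccc2OC1 | target

## Step count and risk

Total steps: 8. Longest linear sequence: 8 steps (from 1 to 14).

**Step 5 (key step).** The carbonate may form the alkoxide only slowly. Prolonged heating would then allow intermolecular etherification to oligomers, or base- and light-induced Z-to-E isomerization of the styrenic alkene, which removes the geometry needed for closure. Telescoping crude 7 into the closure should limit handling of the cis diene.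

Fallback, from 1 and 5, rejoining at 9: the aryl ether bond is still made by SNAr, but intermolecularly and first, and the ring is closed at C4=C5 instead.
- Compound 5 is deprotonated with NaH in THF at 0 °C and added to 1 to give 3-bromo-4-[(2-bromoprop-2-en-1-yl)oxy]benzonitrile F1.
- Twofold Stille coupling with tributyl(vinyl)stannane (Pd(PPh3)4, toluene, 90 °C) gives 3-ethenyl-4-[(2-methylidenebut-3-en-1-yl)oxy]benzonitrile F2.
- Ring-closing metathesis with second-generation Grubbs catalyst RuCl2(=CHPh)(PCy3)(H2IMes) (CH2Cl2, 40 °C, dilute) between the styrene vinyl group and the vinyl terminus of the diene should give 9.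
- The open point of this fallback is competition from six-membered closure through the 1,1-disubstituted alkene.

**Step 4.** The reduction may be incomplete or may continue past the diene, and partial Z-to-E isomerization on the metal surface or in light would erode the geometry.

Fallback, from 4, rejoining at 7 and bypassing 6: the cis alkene is built by stereodefined coupling instead of reduction.
- Rhodium-catalysed trans-hydroboration of the terminal alkyne ([RhCl(cod)]2, P(i-Pr)3, Et3N, pinacolborane, cyclohexane, rt) should give 4-fluoro-3-[(Z)-2-(4,4,5,5-tetramethyl-1,3,2-dioxaborolan-2-yl)ethenyl]benzonitrile F3.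
- Suzuki–Miyaura coupling of F3 with 5 (Pd(PPh3)4, K3PO4, THF/H2O, 50 °C) proceeds with retention at both partners and should give 7.

**Step 3.** Oxidative homocoupling of the electron-poor terminal alkyne may outrun the slow oxidative addition of the 1,1-disubstituted vinyl bromide, and the base may dehydrobrominate 5.

Fallback, from 2 and 5, rejoining at 6: the coupling order is reversed, so that the cheap alkyne can be used in excess against the more reactive aryl bromide.
- Sonogashira coupling of 2 with 5 (Pd(PPh3)4, CuI, Et3N, THF, rt) gives 2-methylidene-4-(trimethylsilyl)but-3-yn-1-ol F4.
- K2CO3 in MeOH gives 2-methylidenebut-3-yn-1-ol F5, which is kept in solution because it is volatile.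
- Sonogashira coupling of F5 with aryl bromide 1 (PdCl2(PPh3)2, CuI, Et3N, THF, 50 °C) should give 6.

**Step 6.** The aluminium aldimine may collapse before the quench, leading to over-reduction to the benzylic amine, or the aldimine may hydrolyse incompletely under a work-up mild enough for the diene.

Fallback, from 9, rejoining at 12 and bypassing 11: the nitrile is hydrolysed instead of partially reduced.
- KOH in EtOH/H2O at reflux, then acidification to about pH 4 with citric acid, gives 3-methylidene-2,3-dihydro-1-benzoxepine-7-carboxylic acid F6.
- LiAlH4 in THF (0 °C to rt) reduces F6 to alcohol 12; it does not attack the non-activated diene.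

## Further compounds

F1 | step 5 | 3-bromo-4-[(2-bromoprop-2-en-1-yl)oxy]benzonitrile | N#Cc1ccc(OCC(Br)=C)c(Br)c1
F2 | step 5 | 3-ethenyl-4-[(2-methylidenebut-3-en-1-yl)oxy]benzonitrile | N#Cc1ccc(OCC(=C)C=C)c(C=C)c1
F3 | step 4 | 4-fluoro-3-[(Z)-2-(4,4,5,5-tetramethyl-1,3,2-dioxaborolan-2-yl)ethenyl]benzonitrile | N#Cc1ccc(F)c(/C=C\B2OC(C)(C)C(C)(C)O2)c1
F4 | step 3 | 2-methylidene-4-(trimethylsilyl)but-3-yn-1-ol | C[Si](C)(C)C#CC(=C)CO
F5 | step 3 | 2-methylidenebut-3-yn-1-ol | C#CC(=C)CO
F6 | step 6 | 3-methylidene-2,3-dihydro-1-benzoxepine-7-carboxylic acid | OC(=O)c1ccc2OCC(=C)C=Cc2c1
A1 | alternative 1 | methyl 2,2-dimethyl-2H-chromene-6-carboxylate | COC(=O)c1ccc2OC(C)(C)C=Cc2c1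
A2 | alternative 1 | methyl (3Z)-3-(3-methylbut-2-en-1-ylidene)-4-oxocyclohexa-1,5-diene-1-carboxylate (ortho-quinone methide) | O=C1C=CC(C(=O)OC)=C/C1=C/C=C(C)C
A3 | alternative 1 | methyl 4-hydroxy-3-[(1Z)-3-methylbuta-1,3-dien-1-yl]benzoate | COC(=O)c1ccc(O)c(/C=C\C(C)=C)c1
A4 | alternative 1 | methyl 3-methyl-2,5-dihydro-1-benzoxepine-7-carboxylate | COC(=O)c1ccc2OCC(C)=CCc2c1
A5 | alternative 2 | 3-methyl-6-[(triisopropylsilyloxy)methyl]-2H-chromene | CC1=Cc2cc(CO[Si](C(C)C)(C(C)C)C(C)C)ccc2OC1
A6 | alternative 2 | 4-bromo-3-methylidene-7-[(triisopropylsilyloxy)methyl]-2,3-dihydro-1-benzoxepine | C=C1COc2ccc(CO[Si](C(C)C)(C(C)C)C(C)C)cc2C=C1Br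
A7 | alternative 3 | methyl 3-(2-oxoethyl)-4-(prop-2-yn-1-yloxy)benzoate | COC(=O)c1ccc(OCC#C)c(CC=O)c1
A8 | alternative 3 | methyl 3-methylidene-4-(triethylsilyloxy)-2,3,4,5-tetrahydro-1-benzoxepine-7-carboxylate (racemic, one enantiomer drawn) | COC(=O)c1ccc2OCC(=C)[C@@H](O[Si](CC)(CC)CC)Cc2c1
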